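The data are calculated with made-up constants, and the scatter is random.

Start with what is left.

the same everywhere: starting material 0.40 M (fed, over 40 min)

| charge | partner | protic impurity | remark | time |
|---|---|---|---|---|
| theta | 1 M | 0.056 M | run made earlier |  |
| gamma | 1 M | 0.088 M | run made earlier |  |
| delta | 2 M | 0.040 M | run made earlier |  |
| flask | 1.00 M | 0.0400 M |  | 3.0 h |

| run | time / h | intermediate / % | isomer of the product / % | starting material / % | target / % |
|---|---|---|---|---|---|
| theta | 0.667 | 18 | 0 | 66 | 2 |
| theta | 1.33 | 30 | 1 | 45 | 10 |
| theta | 2.00 | 33 | 6 | 33 | 19 |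
| theta | 2.50 | 33 | 5 | 25 | 19 |
| theta | 3.00 | 32 | 11 | 18 | 25 |
| gamma | 0.250 | 3 | 0 | 32 | 2 |
| gamma | 0.417 | 5 | 2 | 49 | 0 |
| gamma | 0.833 | 24 | 0 | 58 | 4 |
| gamma | 1.50 | 31 | 4 | 38 | 5 |
| gamma | 3.00 | 29 | 5 | 16 | 21 |
| delta | 0.250 | 5 | 5 | 29 | 0 |
| delta | 0.833 | 36 | 0 | 49 | 7 |
| delta | 1.33 | 48 | 2 | 25 | 16 |
| delta | 2.00 | 51 | 6 | 6 | 24 |
| delta | 3.00 | 35 | 12 | 1 | 39 |

(standard deviation of a reading: 2 percentage points)

- a reading or a percentage of target counts all its forms, free or not
- percentages count the whole charge, also what has not yet gone in

* the largest share of what was charged as starting material, at 3.0 h belongs to (starting material / target / intermediate / isomer of the product)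
* the largest share itself, whichever of these holds it, in percent of the starting material charged

Once the dose is in, the theta run's starting material falls from 33 % at 2.00 h to 18 % at 3.00 h. Read as a fraction left, this gives a pseudo-first-order constant λ = 0.606 h⁻¹ and a time τ = 1.14 h; this half-life of the starting material after the feed is the quantity carried here.

One objection is that the protic impurity might speed that fall. But the gamma run, with 0.088 M of it against 0.056 M, gives 0.577 h⁻¹. The gap of 0.0290 h⁻¹ is smaller than the 0.111 h⁻¹ that one standard deviation on the last theta reading makes.

A second objection is that τ tells how fast intermediate is supplied, not whether it stays. In the theta run the readings of intermediate stand flat near 33 % at 2.50 h, so supply and drain roughly balance there. The drain constant read there is then λ times 25 % over 33 %, or 0.459 h⁻¹, a half-life of 1.51 h, longer than τ.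

The flask differs from the theta run in its impurity. The theta balance at 3.00 h falls short by 14.0 %, close to the 14.0 % that its impurity is of the charge, and the flask's impurity is 10.0 % of its charge. Scaling the theta end by what remains gives, by my own reckoning, intermediate 33.5 % and target 26.2 %.

The forecast names intermediate at 34 %, a little above my figure: “Intermediate stays largest, though target is not far behind”.

The flask gives intermediate at 34.2 %, with target at 25.3 %.

    starting material + partner → intermediate (k = 0.0118 M⁻¹ min⁻¹)
    intermediate → target (k = 0.00731 min⁻¹)
    partner + target ⇌ idle adduct, settled at all times (K = 1.17 M⁻¹)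
    target ⇌ isomer of the product (K = 1.80, k = 0.0145 min⁻¹)
    starting material + protic impurity → quenched substrate (k = 0.208 M⁻¹ min⁻¹)

In the flask, the half-life of intermediate by its conversion into target is 1.6 h at 3.00 h, longer than the τ read from the theta run, and τ carries the flask's 74.3 % of starting material at 0.667 h to an estimated 18.1 % at 3.00 h, against 19.9 % in the flask. Read at 80 min, the same recipe has 33.2 % intermediate, and τ estimates 49.6 % of starting material, which at that reading holds most at 47.7 %.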